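**Strategy**

- Retrosynthesis: the γ-lactone is opened to a C8,C12-diol (C12 oxidation level). The ten-membered ring is then cut at C7–C8 by a retro-oxy-Cope shift that re-forms C5–C10 and leaves a cyclohexenol with alkenyl groups on C5 and C10. These arms are removed at C5–C6 (alkenylmetal plus ketone) and at the C8–O enol ether bond (aldehyde enolate).
- Forward: the six-membered ring C10–C5–C4–C3–C2–C1 is bought as 2-methylcyclohexane-1,3-dione, the two alkenyl arms are attached, the ring grows to the ten-membered carbocycle in one step, and the lactone ring is closed last.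
- Enabling feature: the carbocycle C1–C10 is a latent cyclodec-5-enone, with oxygen on C5, the C9=C10 alkene five atoms further on, the C7/C8 stereodiad between them, and a cis C3=C4 alkene that can be inherited from a cyclohexene.
- Stereochemistry: C10 (later sp2) and C1 come from a desymmetrising oxazaborolidine reduction, and C11 from methyl (S)-3-hydroxy-2-methylpropanoate. C7 and C8 arise by chirality transfer from C10 through a chair transition state, and C5 from a reagent-controlled reduction. C1 is carried as its epimer and inverted by a Mitsunobu acetate formation.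

Key step: step 12

Remark: atom labels C1–C12 in the text are those of the target (C1 and C5 acetoxy carbons, C3=C4 and C9=C10 alkenes, C7/C8 ring fusion, C11 and C12 in the lactone), also for the six-membered precursors. In the systematic names of 8, 12 and 19 the ring locants 1, 2, 3, 4, 5, 6 correspond to target C5, C4, C3, C2, C1, C10. The names of 22–30 use target locants.

**Route**

Step 1
Reactants: 1 2-methylcyclohexane-1,3-dione; 2 allyl bromide
Product: 3 2-allyl-2-methylcyclohexane-1,3-dione
Conditions: NaOH, H2O, n-Bu4NI (cat.), rt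
Reagents that add atoms: none
Why: SN2 C-allylation of the stabilised 1,3-dione enolate in water, where hydrogen bonding to the enolate oxygens disfavours O-allylation, builds the quaternary carbon that becomes C10 without yet defining its configuration.

Step 2
Reactants: 3 2-allyl-2-methylcyclohexane-1,3-dione
Product: 4 (2R,3R)-2-allyl-3-hydroxy-2-methylcyclohexan-1-one (hydroxyl cis to allyl)
Conditions: (S)-2-methyl-CBS-oxazaborolidine (20 mol %), catecholborane, toluene, −78 to −40 °C; MeOH, aq. NaHCO3
Reagents that add atoms: none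
Why: Corey–Bakshi–Shibata reduction desymmetrises the dione: the (S)-catalyst, reading the quaternary carbon as the large group, should give the 3R carbinol (future C1), and hydride enters the carbonyl anti to the larger allyl group, so the quaternary centre (future C10) becomes R, while catecholborane leaves the terminal alkene alone.

Step 3
Reactants: 4 (2R,3R)-2-allyl-3-hydroxy-2-methylcyclohexan-1-one
Product: 5 (2R,3R)-2-allyl-3-[(tert-butyldimethylsilyl)oxy]-2-methylcyclohexan-1-one
Conditions: TBSOTf, 2,6-lutidine, CH2Cl2, −78 to 0 °C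
Reagents that add atoms: tert-butyldimethylsilyl triflate, CC(C)(C)[Si](C)(C)OS(=O)(=O)C(F)(F)F
Why: Silylation of a hindered neopentyl-type secondary alcohol with the silyl triflate and a non-nucleophilic base, which blocks retro-aldol opening of the β-hydroxy ketone in the basic steps that follow and touches no stereocentre.

Step 4
Reactants: 5 (2R,3R)-2-allyl-3-[(tert-butyldimethylsilyl)oxy]-2-methylcyclohexan-1-one
Product: 7 (2R,3R)-2-allyl-3-[(tert-butyldimethylsilyl)oxy]-2,6-dimethylcyclohexan-1-one (both C6 epimers), via lithium enolate 6 (not isolated)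
Conditions: LiN(i-Pr)2, THF, −78 °C; MeI, DMPU, −78 to −20 °C
Reagents that add atoms: iodomethane, CI
Why: Kinetic enolate alkylation that is regiospecific because the ketone can enolise only towards C4 (the other α-carbon, C10, is quaternary), and the configuration of the new methyl-bearing centre is irrelevant because it becomes sp2 in step 5.

Step 5
Reactants: 7 (2R,3R)-2-allyl-3-[(tert-butyldimethylsilyl)oxy]-2,6-dimethylcyclohexan-1-one
Product: 8 (5R,6R)-6-allyl-5-[(tert-butyldimethylsilyl)oxy]-2,6-dimethylcyclohex-2-en-1-one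
Conditions: IBX, toluene/DMSO, 70 °C
Reagents that add atoms: none
Why: IBX dehydrogenation of a ketone through its enol gives the endocyclic C3=C4 enone, the only desaturation possible since C10 is quaternary, and the isolated allyl alkene and the silyl ether are not attacked at this temperature.

Step 6
Reactants: 8 (5R,6R)-6-allyl-5-[(tert-butyldimethylsilyl)oxy]-2,6-dimethylcyclohex-2-en-1-one
Product: 10 2-[(1R,6R)-6-[(tert-butyldimethylsilyl)oxy]-1,3-dimethyl-2-oxocyclohex-3-en-1-yl]acetaldehyde, via diol 9 (not isolated)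
Conditions: OsO4 (cat.), NaIO4, 2,6-lutidine, 1,4-dioxane/H2O, rt
Reagents that add atoms: osmium tetroxide, O=[Os](=O)(=O)=O (transfers the aldehyde oxygen); sodium periodate, [Na+].[O-]I(=O)(=O)=O (terminal oxidant)
Why: Lemieux–Johnson oxidation, in which OsO4 dihydroxylates the electron-rich monosubstituted alkene much faster than the electron-poor trisubstituted enone alkene and NaIO4 cleaves the diol in the same flask; it is placed after the enolate chemistry so that no aldehyde meets LiN(i-Pr)2.

Step 7
Reactants: 10 2-[(1R,6R)-6-[(tert-butyldimethylsilyl)oxy]-1,3-dimethyl-2-oxocyclohex-3-en-1-yl]acetaldehyde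
Product: 12 (5R,6R)-5-[(tert-butyldimethylsilyl)oxy]-6-[(E)-2-(methoxymethoxy)ethenyl]-2,6-dimethylcyclohex-2-en-1-one, via potassium enolate 11 (not isolated)
Conditions: KN(SiMe3)2, THF, −78 °C; MOMCl, −78 to 0 °C
Reagents that add atoms: chloromethyl methyl ether, COCCl
Why: O-alkylation of a potassium aldehyde enolate by a hard α-chloro ether: the aldehyde α-hydrogens are the most acidic in the molecule, and the tertiary C10 substituent avoids the metal-bound oxygen both in the deprotonation transition state and in the enol ether, which should give the E geometry that step 12 needs.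

Step 8
Reactants: 13 methyl (S)-3-hydroxy-2-methylpropanoate
Product: 14 methyl (S)-3-(methoxymethoxy)-2-methylpropanoate
Conditions: MOMCl, i-Pr2NEt, CH2Cl2, 0 °C to rt
Reagents that add atoms: chloromethyl methyl ether, COCCl
Why: Standard acetal protection of a primary alcohol under mild amine-base conditions that do not epimerise the α-stereocentre (future C11), with the same protecting group as on O8 so that both are removed together later.

Step 9
Reactants: 14 methyl (S)-3-(methoxymethoxy)-2-methylpropanoate
Product: 15 (S)-3-(methoxymethoxy)-2-methylpropanal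
Conditions: i-Bu2AlH, CH2Cl2, −78 °C; MeOH, aq. potassium sodium tartrate
Reagents that add atoms: none
Why: Partial ester reduction in which the tetrahedral aluminium hemiacetal persists at −78 °C and releases the aldehyde only on work-up, and the aldehyde is used crude at once to avoid α-epimerisation.

Step 10
Reactants: 15 (S)-3-(methoxymethoxy)-2-methylpropanal
Product: 16 (R,E)-1-iodo-4-(methoxymethoxy)-3-methylbut-1-ene
Conditions: CrCl2, CHI3, THF/1,4-dioxane, 0 °C to rt
Reagents that add atoms: iodoform, IC(I)I
Why: Takai olefination, in which the geminal dichromium reagent formed from CHI3 and divalent chromium adds to the aldehyde and eliminates to the (E)-alkenyl iodide under non-basic conditions that preserve the adjacent stereocentre.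

Step 11
Reactants: 16 (R,E)-1-iodo-4-(methoxymethoxy)-3-methylbut-1-ene; 12 (5R,6R)-5-[(tert-butyldimethylsilyl)oxy]-6-[(E)-2-(methoxymethoxy)ethenyl]-2,6-dimethylcyclohex-2-en-1-one
Product: 19 (1S,5R,6R)-5-[(tert-butyldimethylsilyl)oxy]-6-[(E)-2-(methoxymethoxy)ethenyl]-1-[(1E,3R)-4-(methoxymethoxy)-3-methylbut-1-en-1-yl]-2,6-dimethylcyclohex-2-en-1-ol, via alkenyllithium 17 (not isolated), via alkenylcerium dichloride 18 (not isolated)
Conditions: 16, t-BuLi (2 equiv), Et2O, −78 °C; CeCl3, THF, −78 °C; then 12, −78 °C; aq. NaHCO3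
Reagents that add atoms: none
Why: Iodine–lithium exchange with retention of alkene geometry, transmetalation to the weakly basic organocerium reagent (no γ-deprotonation of the enone) and 1,2-addition to the hindered carbonyl; the face syn to the C10 alkenyl group is blocked in either half-chair, by the axial alkenyl group itself or by a syn-axial silyloxy group at C1, so the nucleophile enters from the other face and the two alkenyl groups end up trans (new C5 carbinol).

Step 12
Reactants: 19 (1S,5R,6R)-5-[(tert-butyldimethylsilyl)oxy]-6-[(E)-2-(methoxymethoxy)ethenyl]-1-[(1E,3R)-4-(methoxymethoxy)-3-methylbut-1-en-1-yl]-2,6-dimethylcyclohex-2-en-1-ol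
Product: 22 (1R,7S,8S,3Z,9E)-1-[(tert-butyldimethylsilyl)oxy]-8-(methoxymethoxy)-7-[(2R)-1-(methoxymethoxy)propan-2-yl]-4,10-dimethylcyclodeca-3,9-dien-5-one, via potassium alkoxide 20 (not isolated), via potassium enolate 21 (not isolated)
Conditions: KH, 18-crown-6, THF, 0 °C to rt; then −78 °C, aq. NH4Cl
Reagents that add atoms: none
Why: Anionic oxy-Cope rearrangement, the charge-accelerated [3,3]-sigmatropic shift established for trans-1,2-dialkenylcyclohexanols and 1,6-dialkenylcyclohex-2-enols: in the crown-ether-separated alkoxide 20 the C5–C10 bond breaks while C7–C8 forms, and the resulting enolate 21 is protonated at C6 on quench. The ten-membered ring is not closed from an open chain but grows out of the cyclohexene by insertion of the four alkenyl carbons C6–C9 between C5 and C10 through a six-membered chair transition state fused to the old ring, so the entropic cost of medium-ring closure is avoided. C7 and C8 are created together: both migrating alkenes are E, so the C8 methoxymethoxy group and the C7 side chain are equatorial on the chair with their hydrogens anti, and the R configuration of quaternary C10 (ring bond C10–C1 equatorial, methyl axial) decides which alkene faces meet, giving 7S,8S. The same chair places C1 anti to C8 across the new double bond, hence (E)-C9=C10, and the former cyclohexene bond is carried over untouched as the (Z)-C3=C4 enone. The step needs the trans, diequatorial arrangement of the two alkenyl groups, which step 11 secures, at the price of an axial silyloxy group at C1; the tertiary hydroxyl is the only acidic site, so KH does nothing else.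

Step 13
Reactants: 22 (1R,7S,8S,3Z,9E)-1-[(tert-butyldimethylsilyl)oxy]-8-(methoxymethoxy)-7-[(2R)-1-(methoxymethoxy)propan-2-yl]-4,10-dimethylcyclodeca-3,9-dien-5-one
Product: 23 (1R,5R,7S,8S,3Z,9E)-1-[(tert-butyldimethylsilyl)oxy]-8-(methoxymethoxy)-7-[(2R)-1-(methoxymethoxy)propan-2-yl]-4,10-dimethylcyclodeca-3,9-dien-5-ol
Conditions: (S)-2-methyl-CBS-oxazaborolidine, catecholborane, toluene, −78 °C; MeOH, aq. NaHCO3
Reagents that add atoms: none
Why: Corey–Bakshi–Shibata 1,2-reduction of the α-methyl enone under reagent control: with the alkenyl carbon C4 as the large group and the C6 methylene as the small one, the (S)-catalyst is expected to give the 5R allylic alcohol, and catecholborane at low temperature neither hydroborates the alkenes nor reduces in the conjugate sense.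

Step 14
Reactants: 23 (1R,5R,7S,8S,3Z,9E)-1-[(tert-butyldimethylsilyl)oxy]-8-(methoxymethoxy)-7-[(2R)-1-(methoxymethoxy)propan-2-yl]-4,10-dimethylcyclodeca-3,9-dien-5-ol
Product: 24 (1R,5R,7S,8S,3Z,9E)-5-acetoxy-1-[(tert-butyldimethylsilyl)oxy]-8-(methoxymethoxy)-7-[(2R)-1-(methoxymethoxy)propan-2-yl]-4,10-dimethylcyclodeca-3,9-diene
Conditions: Ac2O, pyridine, DMAP (cat.), CH2Cl2, 0 °C to rt
Reagents that add atoms: acetic anhydride, CC(=O)OC(C)=O
Why: DMAP-catalysed acylation of the only free hydroxyl with retention at C5, the silyl ether and the acetals being inert.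

Step 15
Reactants: 24 (1R,5R,7S,8S,3Z,9E)-5-acetoxy-1-[(tert-butyldimethylsilyl)oxy]-8-(methoxymethoxy)-7-[(2R)-1-(methoxymethoxy)propan-2-yl]-4,10-dimethylcyclodeca-3,9-diene
Product: 25 (1R,5R,7S,8S,3Z,9E)-5-acetoxy-8-(methoxymethoxy)-7-[(2R)-1-(methoxymethoxy)propan-2-yl]-4,10-dimethylcyclodeca-3,9-dien-1-ol
Conditions: HF·pyridine, pyridine, THF, 0 °C to rt
Reagents that add atoms: none
Why: Fluoride desilylation under buffered, non-basic conditions, chosen because a free C1 alkoxide would sit in the ring 1,5-diene (C9=C10–C1–C2–C3=C4) and could trigger a second oxy-Cope shift or acetyl migration, whereas the acetate and the acetals survive pyridine-buffered HF.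

Step 16
Reactants: 25 (1R,5R,7S,8S,3Z,9E)-5-acetoxy-8-(methoxymethoxy)-7-[(2R)-1-(methoxymethoxy)propan-2-yl]-4,10-dimethylcyclodeca-3,9-dien-1-ol
Product: 26 (1S,5R,7S,8S,3Z,9E)-1,5-diacetoxy-8-(methoxymethoxy)-7-[(2R)-1-(methoxymethoxy)propan-2-yl]-4,10-dimethylcyclodeca-3,9-diene
Conditions: AcOH, PPh3, DIAD, toluene, 0 °C to rt
Reagents that add atoms: acetic acid, CC(=O)O
Why: Mitsunobu reaction in which the C1 alcohol is activated as its alkoxyphosphonium ion and displaced by acetate in an SN2 process with inversion, turning the 1R carbinol used for stereocontrol into the 1S acetate of the target.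

Step 17
Reactants: 26 (1S,5R,7S,8S,3Z,9E)-1,5-diacetoxy-8-(methoxymethoxy)-7-[(2R)-1-(methoxymethoxy)propan-2-yl]-4,10-dimethylcyclodeca-3,9-diene
Product: 28 (1S,5R,7S,8S,3Z,9E)-1,5-diacetoxy-7-[(2R)-1-hydroxypropan-2-yl]-4,10-dimethylcyclodeca-3,9-dien-8-ol, via bis(bromomethyl) ether 27 (not isolated)
Conditions: Me2BBr, CH2Cl2, −78 °C; then THF/aq. NaHCO3, −78 °C to rt
Reagents that add atoms: none
Why: Lewis-acid acetal cleavage in which the bromoborane coordinates the methoxy oxygen of each methoxymethyl ether and cleaves it at −78 °C to a bromomethyl ether that hydrolyses on bicarbonate quench, aprotic conditions under which the esters and the transannularly reactive diene should be left alone and no stereocentre is involved.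

Step 18
Reactants: 28 (1S,5R,7S,8S,3Z,9E)-1,5-diacetoxy-7-[(2R)-1-hydroxypropan-2-yl]-4,10-dimethylcyclodeca-3,9-dien-8-ol
Product: 30 CNP0226482.6 (1S,5R,7S,8S,11R,3Z,9E)-1,5-diacetoxygermacra-3,9-dien-12,8-olide, via lactol 29 (not isolated)
Conditions: TEMPO (cat.), PhI(OAc)2, CH2Cl2, rt
Reagents that add atoms: none
Why: Oxoammonium-mediated oxidative lactonisation of a 1,4-diol: the primary C12 alcohol is oxidised selectively to the aldehyde, the C8 hydroxyl traps it as the five-membered lactol, and this is oxidised on to the trans-fused γ-lactone whose configuration at C7, C8 and C11 is already fixed.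

**Compound list**

1 | 2-methylcyclohexane-1,3-dione | CC1C(=O)CCCC1=O | starting material
2 | allyl bromide | C=CCBr | starting material
3 | 2-allyl-2-methylcyclohexane-1,3-dione | C=CCC1(C)C(=O)CCCC1=O | intermediate
4 | (2R,3R)-2-allyl-3-hydroxy-2-methylcyclohexan-1-one | C=CC[C@@]1(C)C(=O)CCC[C@H]1O | intermediate
5 | (2R,3R)-2-allyl-3-[(tert-butyldimethylsilyl)oxy]-2-methylcyclohexan-1-one | C=CC[C@@]1(C)C(=O)CCC[C@H]1O[Si](C)(C)C(C)(C)C | intermediate
6 | lithium enolate of 5 (not isolated) | C=CC[C@@]1(C)C(O[Li])=CCC[C@H]1O[Si](C)(C)C(C)(C)C | intermediate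
7 | (2R,3R)-2-allyl-3-[(tert-butyldimethylsilyl)oxy]-2,6-dimethylcyclohexan-1-one, both C6 epimers | C=CC[C@@]1(C)C(=O)C(C)CC[C@H]1O[Si](C)(C)C(C)(C)C | intermediate
8 | (5R,6R)-6-allyl-5-[(tert-butyldimethylsilyl)oxy]-2,6-dimethylcyclohex-2-en-1-one | C=CC[C@@]1(C)C(=O)C(C)=CC[C@H]1O[Si](C)(C)C(C)(C)C | intermediate
9 | (5R,6R)-5-[(tert-butyldimethylsilyl)oxy]-6-(2,3-dihydroxypropyl)-2,6-dimethylcyclohex-2-en-1-one (not isolated) | OCC(O)C[C@@]1(C)C(=O)C(C)=CC[C@H]1O[Si](C)(C)C(C)(C)C | intermediate
10 | 2-[(1R,6R)-6-[(tert-butyldimethylsilyl)oxy]-1,3-dimethyl-2-oxocyclohex-3-en-1-yl]acetaldehyde | O=CC[C@@]1(C)C(=O)C(C)=CC[C@H]1O[Si](C)(C)C(C)(C)C | intermediate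
11 | potassium (E)-enolate of aldehyde 10 (not isolated) | [K]O/C=C/[C@@]1(C)C(=O)C(C)=CC[C@H]1O[Si](C)(C)C(C)(C)C | intermediate
12 | (5R,6R)-5-[(tert-butyldimethylsilyl)oxy]-6-[(E)-2-(methoxymethoxy)ethenyl]-2,6-dimethylcyclohex-2-en-1-one | COCO/C=C/[C@@]1(C)C(=O)C(C)=CC[C@H]1O[Si](C)(C)C(C)(C)C | intermediate
13 | methyl (S)-3-hydroxy-2-methylpropanoate | COC(=O)[C@@H](C)CO | starting material
14 | methyl (S)-3-(methoxymethoxy)-2-methylpropanoate | COCOC[C@H](C)C(=O)OC | intermediate
15 | (S)-3-(methoxymethoxy)-2-methylpropanal | COCOC[C@H](C)C=O | intermediate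
16 | (R,E)-1-iodo-4-(methoxymethoxy)-3-methylbut-1-ene | COCOC[C@H](C)/C=C/I | intermediate
17 | (R,E)-[4-(methoxymethoxy)-3-methylbut-1-en-1-yl]lithium (not isolated) | COCOC[C@H](C)/C=C/[Li] | intermediate
18 | (R,E)-[4-(methoxymethoxy)-3-methylbut-1-en-1-yl]cerium dichloride (not isolated) | COCOC[C@H](C)/C=C/[Ce](Cl)Cl | intermediate
19 | (1S,5R,6R)-5-[(tert-butyldimethylsilyl)oxy]-6-[(E)-2-(methoxymethoxy)ethenyl]-1-[(1E,3R)-4-(methoxymethoxy)-3-methylbut-1-en-1-yl]-2,6-dimethylcyclohex-2-en-1-ol | COCO/C=C/[C@@]1(C)[C@](O)(/C=C/[C@@H](C)COCOC)C(C)=CC[C@H]1O[Si](C)(C)C(C)(C)C | intermediate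
20 | potassium alkoxide of 19 (not isolated) | COCO/C=C/[C@@]1(C)[C@](O[K])(/C=C/[C@@H](C)COCOC)C(C)=CC[C@H]1O[Si](C)(C)C(C)(C)C | intermediate
21 | potassium C5=C6 enolate of ketone 22 (not isolated) | [K]O/C1=C\[C@@H]([C@@H](C)COCOC)[C@H](OCOC)/C=C(C)/[C@H](O[Si](C)(C)C(C)(C)C)C/C=C1/C | intermediate
22 | (1R,7S,8S,3Z,9E)-1-[(tert-butyldimethylsilyl)oxy]-8-(methoxymethoxy)-7-[(2R)-1-(methoxymethoxy)propan-2-yl]-4,10-dimethylcyclodeca-3,9-dien-5-one | O=C1C[C@@H]([C@@H](C)COCOC)[C@H](OCOC)/C=C(C)/[C@H](O[Si](C)(C)C(C)(C)C)C/C=C1/C | intermediate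
23 | (1R,5R,7S,8S,3Z,9E)-1-[(tert-butyldimethylsilyl)oxy]-8-(methoxymethoxy)-7-[(2R)-1-(methoxymethoxy)propan-2-yl]-4,10-dimethylcyclodeca-3,9-dien-5-ol | O[C@@H]1C[C@@H]([C@@H](C)COCOC)[C@H](OCOC)/C=C(C)/[C@H](O[Si](C)(C)C(C)(C)C)C/C=C1/C | intermediate
24 | 5-acetate of 23 | CC(=O)O[C@@H]1C[C@@H]([C@@H](C)COCOC)[C@H](OCOC)/C=C(C)/[C@H](O[Si](C)(C)C(C)(C)C)C/C=C1/C | intermediate
25 | (1R,5R,7S,8S,3Z,9E)-5-acetoxy-8-(methoxymethoxy)-7-[(2R)-1-(methoxymethoxy)propan-2-yl]-4,10-dimethylcyclodeca-3,9-dien-1-ol | CC(=O)O[C@@H]1C[C@@H]([C@@H](C)COCOC)[C@H](OCOC)/C=C(C)/[C@H](O)C/C=C1/C | intermediate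
26 | (1S,5R,7S,8S,3Z,9E)-1,5-diacetoxy-8-(methoxymethoxy)-7-[(2R)-1-(methoxymethoxy)propan-2-yl]-4,10-dimethylcyclodeca-3,9-diene | CC(=O)O[C@@H]1C[C@@H]([C@@H](C)COCOC)[C@H](OCOC)/C=C(C)/[C@@H](OC(C)=O)C/C=C1/C | intermediate
27 | bis(bromomethyl) ether of diol 28 (not isolated) | CC(=O)O[C@@H]1C[C@@H]([C@@H](C)COCBr)[C@H](OCBr)/C=C(C)/[C@@H](OC(C)=O)C/C=C1/C | intermediate
28 | (1S,5R,7S,8S,3Z,9E)-1,5-diacetoxy-7-[(2R)-1-hydroxypropan-2-yl]-4,10-dimethylcyclodeca-3,9-dien-8-ol | CC(=O)O[C@@H]1C[C@@H]([C@@H](C)CO)[C@H](O)/C=C(C)/[C@@H](OC(C)=O)C/C=C1/C | intermediate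
29 | lactol, C12 hemiacetal closed onto O8 (not isolated) | CC(=O)O[C@H]1C/C=C(/C)[C@H](OC(C)=O)C[C@@H]2[C@@H](/C=C/1C)OC(O)[C@@H]2C | intermediate
30 | CNP0226482.6, (1S,5R,7S,8S,11R,3Z,9E)-1,5-diacetoxygermacra-3,9-dien-12,8-olide | CC(=O)O[C@H]1C/C=C(/C)[C@H](OC(C)=O)C[C@@H]2[C@@H](/C=C/1C)OC(=O)[C@@H]2C | target

**Step count**

Total: 18 steps. Longest linear sequence: 15 steps (steps 1–7 and 11–18, from 2-methylcyclohexane-1,3-dione). The alkenyl iodide is made in 3 steps (8–10) and joins at step 11.

**Steps most likely to fail**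

Step 13. Hydride delivery to C5 may be governed by the conformation of the ten-membered enone instead of by the catalyst, which would erode or reverse the facial selectivity. The fallback sets out from ketone 22 and comes back at acetate 24. The ketone is reduced under substrate control (NaBH4, CeCl3·7H2O, MeOH, −78 °C). If this delivers the 5S allylic alcohol F1, the centre is corrected while the ester is installed, by a Mitsunobu reaction with acetic acid (PPh3, DIAD, toluene). This gives 24 with inversion and replaces steps 13 and 14.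

Step 7. The enolate may be alkylated on carbon, or on oxygen without geometric control, and a Z enol ether would place the C8 oxygen axial in step 12 and deliver the wrong C8 configuration. The fallback sets out from aldehyde 10 and comes back at 12, and it moves the geometry from kinetic to thermodynamic control. The thermodynamic potassium enolate (KH, THF, DMPU, then MOMCl) is O-alkylated without regard to geometry, giving 12 together with the (Z)-enol ether F2. The mixture is then equilibrated by reversible thiyl-radical addition (PhSSPh cat., hν, benzene). With a quaternary carbon on the alkene the E isomer should dominate at equilibrium, and any remaining Z material is separated and resubmitted.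

Step 16. The hindered allylic C1 alkoxyphosphonium ion may eliminate to a diene or be attacked with allylic transposition at C9 instead of undergoing clean SN2 inversion. The fallback sets out from alcohol 25 and comes back at diacetate 26, and it replaces substitution by oxidation and reduction. Dess–Martin periodinane (NaHCO3, CH2Cl2, 0 °C) gives the C1 enone F3. This is reduced without delay with (R)-2-methyl-CBS-oxazaborolidine and catecholborane (toluene, −78 °C; C10 as the large group) to the 1S alcohol F4. Acetylation (Ac2O, pyridine, DMAP) then gives 26.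

**Further compounds**

F1 | step 13 | (1R,5S,7S,8S,3Z,9E)-1-[(tert-butyldimethylsilyl)oxy]-8-(methoxymethoxy)-7-[(2R)-1-(methoxymethoxy)propan-2-yl]-4,10-dimethylcyclodeca-3,9-dien-5-ol | O[C@H]1C[C@@H]([C@@H](C)COCOC)[C@H](OCOC)/C=C(C)/[C@H](O[Si](C)(C)C(C)(C)C)C/C=C1/C
F2 | step 7 | (5R,6R)-5-[(tert-butyldimethylsilyl)oxy]-6-[(Z)-2-(methoxymethoxy)ethenyl]-2,6-dimethylcyclohex-2-en-1-one | COCO/C=C\[C@@]1(C)C(=O)C(C)=CC[C@H]1O[Si](C)(C)C(C)(C)C
F3 | step 16 | (5R,7S,8S,3Z,9E)-5-acetoxy-8-(methoxymethoxy)-7-[(2R)-1-(methoxymethoxy)propan-2-yl]-4,10-dimethylcyclodeca-3,9-dien-1-one | CC(=O)O[C@@H]1C[C@@H]([C@@H](C)COCOC)[C@H](OCOC)/C=C(C)/C(=O)C/C=C1/C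
F4 | step 16 | (1S,5R,7S,8S,3Z,9E)-5-acetoxy-8-(methoxymethoxy)-7-[(2R)-1-(methoxymethoxy)propan-2-yl]-4,10-dimethylcyclodeca-3,9-dien-1-ol | CC(=O)O[C@@H]1C[C@@H]([C@@H](C)COCOC)[C@H](OCOC)/C=C(C)/[C@@H](O)C/C=C1/C
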